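**Retrosynthetic overview**

- The strategy rests on one feature: C2' of ring B carries a prenyl group wedged between C1' (bonded to C2 of ring C) and the oxygen-bearing C3'. That C2'–CH2 bond is made late by a [3,3] shift from O3', and the freed 3'-OH then becomes the 3'-OMe.
- The rearrangement precursor is the 3'-O-(1,1-dimethylallyl) ether of a tri-MOM (2S)-8-prenylflavanone, made from the 3'-phenol by palladium-catalysed O-allylation with a tertiary allylic carbonate.
- The C2–C1' bond and the only stereocentre come from a rhodium-catalysed asymmetric 1,4-addition of a ring-B boronic acid to 5,7-bis(MOM-oxy)-8-prenylchromone.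
- The 8-prenyl group is placed on the chromone by a Claisen–Cope shift from a 5-O-prenyl ether. The boronic acid comes from 5-bromosalicylaldehyde by MOM protection, Dakin oxidation, silylation and borylation.
- No ring is built: rings A and C are bought together as 5,7-dihydroxychromone and ring B as the aldehyde. Ring C is only saturated at C2 (step 9).

Key step: step 13

Assumption: the (S)-configured biaryl diphosphine is taken to give the (2S)-flavanone in step 9, as the facial model for rhodium-catalysed additions to cyclic enones predicts. The sense of induction would be checked on the first batch (chiral HPLC, CD) and the antipodal ligand used if it is the reverse.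

**Route**

Step 1
Reactants: 1 5,7-dihydroxychromone
Product: 2 5-hydroxy-7-(methoxymethoxy)chromone
Conditions: MOMCl (1.1 equiv), K2CO3, acetone, 0 °C → rt
Reagents that add atoms: chloromethyl methyl ether (MOMCl), COCCl
Why: Williamson-type O-alkylation takes the free, more acidic 7-OH, while the 5-OH stays locked in its hydrogen bond to the C4 carbonyl.

Step 2
Reactants: 2 5-hydroxy-7-(methoxymethoxy)chromone; 3 prenyl bromide
Product: 4 7-(methoxymethoxy)-5-(3-methylbut-2-enyloxy)chromone
Conditions: K2CO3, DMF, 50 °C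
Reagents that add atoms: none
Why: Williamson ether synthesis under more forcing conditions alkylates the chelated 5-OH, the only hydroxyl left, at the primary carbon of the allylic bromide (SN2).

Step 3
Reactants: 4 7-(methoxymethoxy)-5-(3-methylbut-2-enyloxy)chromone
Product: 7 5-hydroxy-7-(methoxymethoxy)-8-(3-methylbut-2-enyl)chromone, via ortho-dienone 5 (not isolated), via para-dienone 6 (not isolated)
Conditions: Eu(fod)3 (10 mol%; fod = 6,6,7,7,8,8,8-heptafluoro-2,2-dimethyloctane-3,5-dionate), NaHCO3, PhCl, 85 °C
Reagents that add atoms: none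
Why: Tandem Claisen–Cope (para-Claisen) rearrangement: Eu(fod)3 bound between O5 and the C4 carbonyl speeds the [3,3] shift of the prenyl ether to C6, the only ortho CH, and a Cope shift then carries the group from dienone 5 to C8 as a normal prenyl group in dienone 6, which enolises to the chelated 5-phenol, so the site (para to O5) is fixed by where the ether sits.

Step 4
Reactants: 7 5-hydroxy-7-(methoxymethoxy)-8-(3-methylbut-2-enyl)chromone
Product: 9 5,7-bis(methoxymethoxy)-8-(3-methylbut-2-enyl)chromone, via sodium phenoxide 8 (not isolated)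
Conditions: NaH, DMF, 0 °C; then MOMCl, 0 °C → rt
Reagents that add atoms: chloromethyl methyl ether (MOMCl), COCCl
Why: Irreversible deprotonation breaks the 5-OH chelate and the phenoxide is O-alkylated (Williamson); the chromone has no stereocentre and no group that the base can harm.

Step 5
Reactants: 10 5-bromosalicylaldehyde
Product: 11 5-bromo-2-(methoxymethoxy)benzaldehyde
Conditions: MOMCl, K2CO3, acetone, rt
Reagents that add atoms: chloromethyl methyl ether (MOMCl), COCCl
Why: Williamson-type MOM protection of the acidic salicylaldehyde phenol, which will become O4' of ring B (para to the bromine).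

Step 6
Reactants: 11 5-bromo-2-(methoxymethoxy)benzaldehyde
Product: 13 5-bromo-2-(methoxymethoxy)phenol, via aryl formate 12 (not isolated)
Conditions: mCPBA, CH2Cl2, rt; then K2CO3 (cat.), MeOH, rt
Reagents that add atoms: 3-chloroperbenzoic acid (mCPBA), OOC(=O)c1cccc(Cl)c1
Why: Baeyer–Villiger (Dakin-type) oxidation: the electron-rich ortho-alkoxyaryl group migrates in the Criegee intermediate to give the formate, which mild methanolysis cleaves to the phenol that will become O3'.

Step 7
Reactants: 13 5-bromo-2-(methoxymethoxy)phenol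
Product: 14 [5-bromo-2-(methoxymethoxy)phenoxy](tert-butyl)dimethylsilane
Conditions: TBSCl, imidazole, DMF, rt
Reagents that add atoms: tert-butyldimethylsilyl chloride (TBSCl), CC(C)(C)[Si](C)(C)Cl
Why: Imidazole-promoted silylation masks the phenol so that it cannot quench the aryllithium or the aryl–rhodium species, and the silyl ether can later be removed by fluoride without touching the MOM groups.

Step 8
Reactants: 14 [5-bromo-2-(methoxymethoxy)phenoxy](tert-butyl)dimethylsilane
Product: 17 [3-(tert-butyldimethylsilyloxy)-4-(methoxymethoxy)phenyl]boronic acid, via aryllithium 15 (not isolated), via lithium triisopropoxyborate 16 (not isolated)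
Conditions: B(Oi-Pr)3, n-BuLi, THF/PhMe, −78 °C; then dil. aq. HCl to pH 6, 0 °C
Reagents that add atoms: triisopropyl borate, CC(C)OB(OC(C)C)OC(C)C; water, O
Why: Bromine–lithium exchange at −78 °C is faster than ortho-lithiation next to OMOM, the aryllithium is trapped at once by the borate already present (in situ quench), and mild hydrolysis of the ate complex gives the boronic acid.

Step 9
Reactants: 9 5,7-bis(methoxymethoxy)-8-(3-methylbut-2-enyl)chromone; 17 [3-(tert-butyldimethylsilyloxy)-4-(methoxymethoxy)phenyl]boronic acid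
Product: 18 (2S)-2-[3-(tert-butyldimethylsilyloxy)-4-(methoxymethoxy)phenyl]-5,7-bis(methoxymethoxy)-8-(3-methylbut-2-enyl)chroman-4-one
Conditions: [RhCl(C2H4)2]2 (2.5 mol%), (S)-2,2'-bis[bis(3,4,5-trifluorophenyl)phosphino]-6,6'-dimethoxybiphenyl (5.5 mol%), aq. KOH (20 mol%), 17 (2.5 equiv), PhMe/H2O, 20 °C
Reagents that add atoms: none
Why: Rhodium-catalysed asymmetric 1,4-addition (Hayashi–Miyaura reaction) to the chromone: the aryl–rhodium species carrying the electron-poor chiral diphosphine inserts the C2=C3 bond on one face, which sets C2 as (S), and fast protonation of the rhodium enolate by water at 20 °C releases the flavanone before ring opening can erode the ee.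

Step 10
Reactants: 18 (2S)-2-[3-(tert-butyldimethylsilyloxy)-4-(methoxymethoxy)phenyl]-5,7-bis(methoxymethoxy)-8-(3-methylbut-2-enyl)chroman-4-one
Product: 19 (2S)-2-[3-hydroxy-4-(methoxymethoxy)phenyl]-5,7-bis(methoxymethoxy)-8-(3-methylbut-2-enyl)chroman-4-one
Conditions: n-Bu4NF, AcOH (1:1), THF, 0 °C
Reagents that add atoms: none
Why: Buffered fluoride desilylation cleaves the aryl silyl ether; acetic acid keeps the medium from turning basic, so the MOM ethers survive and C2 is not epimerised by retro-oxa-Michael opening.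

Step 11
Reactants: 20 2-methylbut-3-en-2-ol
Product: 22 methyl 2-methylbut-3-en-2-yl carbonate, via lithium alkoxide 21 (not isolated)
Conditions: n-BuLi, THF, −78 °C; then ClCO2Me, −78 → 0 °C
Reagents that add atoms: methyl chloroformate, COC(=O)Cl
Why: Acylation of the lithium alkoxide of the hindered tertiary allylic alcohol with the chloroformate gives the mixed carbonate needed as the π-allyl source.

Step 12
Reactants: 19 (2S)-2-[3-hydroxy-4-(methoxymethoxy)phenyl]-5,7-bis(methoxymethoxy)-8-(3-methylbut-2-enyl)chroman-4-one; 22 methyl 2-methylbut-3-en-2-yl carbonate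
Product: 23 (2S)-2-[3-(2-methylbut-3-en-2-yloxy)-4-(methoxymethoxy)phenyl]-5,7-bis(methoxymethoxy)-8-(3-methylbut-2-enyl)chroman-4-one
Conditions: Pd(PPh3)4 (5 mol%), 22 (2 equiv), THF, 0 °C → rt
Reagents that add atoms: none
Why: Palladium-catalysed decarboxylative allylic etherification (Tsuji–Trost type): zerovalent palladium ionises 22 to a 1,1-dimethyl-π-allyl complex and methoxide, the methoxide deprotonates only the 3'-phenol, and the phenoxide attacks the more substituted allyl terminus under kinetic control, which gives the tertiary ether under near-neutral conditions that leave C2 alone.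

Step 13
Reactants: 23 (2S)-2-[3-(2-methylbut-3-en-2-yloxy)-4-(methoxymethoxy)phenyl]-5,7-bis(methoxymethoxy)-8-(3-methylbut-2-enyl)chroman-4-one
Product: 25 (2S)-2-[3-hydroxy-4-(methoxymethoxy)-2-(3-methylbut-2-enyl)phenyl]-5,7-bis(methoxymethoxy)-8-(3-methylbut-2-enyl)chroman-4-one, via ring-B dienone 24 (not isolated)
Conditions: PhMe (degassed), 110 °C, sealed tube
Reagents that add atoms: none
Why: Heating folds the aryl 1,1-dimethylallyl ether into a chair-like six-membered transition state in which the terminal CH2 bonds to C2' as the O–C(CH3)2 bond breaks, so allyl transposition turns the tertiary ether into the normal 3-methylbut-2-enyl group in dienone 24, which enolises to phenol 25. The closest known reaction is the thermal ortho-Claisen rearrangement of catechol-type aryl 1,1-dimethylallyl ethers to ortho-prenylphenols, which runs near 100–120 °C because the gem-dimethyl group weakens the O–C bond. No ring is closed; one skeletal C–C bond is made. No stereocentre is created: the C2' centre of 24 is lost on enolisation, and C2 of ring C takes no part and should stay (2S) because the medium is neutral and aprotic, so nothing starts the retro-oxa-Michael opening to a chalcone. The step needs C2' over C4' and C6': C4' carries the OMOM group, so a shift to it gives a dienone that cannot enolise and can only revert or pass on by a slower Cope shift that would form a quaternary carbon–aryl bond at C6', whereas the C2' dienone aromatises at once and drains the equilibrium. Delivery from O3' is intramolecular, so the crowded site between ring C and O3' is reached while the electron-rich C6 of ring A and the C8 prenyl group are left alone.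

Step 14
Reactants: 25 (2S)-2-[3-hydroxy-4-(methoxymethoxy)-2-(3-methylbut-2-enyl)phenyl]-5,7-bis(methoxymethoxy)-8-(3-methylbut-2-enyl)chroman-4-one
Product: 26 (2S)-2-[3-methoxy-4-(methoxymethoxy)-2-(3-methylbut-2-enyl)phenyl]-5,7-bis(methoxymethoxy)-8-(3-methylbut-2-enyl)chroman-4-one
Conditions: Me3SiCHN2, i-Pr2NEt, MeCN/MeOH, rt
Reagents that add atoms: trimethylsilyldiazomethane, C[Si](C)(C)C=[N+]=[N-]
Why: O-Methylation of the phenol by trimethylsilyldiazomethane, with methanol as proton source, runs under nearly neutral conditions, so the flavanone ring is not opened and C2 keeps its configuration, and the ketone and alkenes do not react without a Lewis acid.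

Step 15
Reactants: 26 (2S)-2-[3-methoxy-4-(methoxymethoxy)-2-(3-methylbut-2-enyl)phenyl]-5,7-bis(methoxymethoxy)-8-(3-methylbut-2-enyl)chroman-4-one
Product: 27 (2S)-5,7-dihydroxy-2-[4-hydroxy-3-methoxy-2-(3-methylbut-2-enyl)phenyl]-8-(3-methylbut-2-enyl)chroman-4-one (CNP0282226.1)
Conditions: HCl (3 M aq.), MeOH, 40 °C
Reagents that add atoms: none
Why: Acid-catalysed transacetalisation of the three aryl MOM ethers to methanol frees the phenols; the 2'-prenyl group has no free ortho hydroxyl, and a short reaction in dilute acid should keep hydration, chroman formation at the 8-prenyl group and epimerisation at C2 slow.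

**Compound list**

1 | 5,7-dihydroxy-4H-chromen-4-one (5,7-dihydroxychromone) | O=c1ccoc2cc(O)cc(O)c12 | starting material
2 | 5-hydroxy-7-(methoxymethoxy)-4H-chromen-4-one | COCOc1cc(O)c2c(=O)ccoc2c1 | intermediate
3 | prenyl bromide (1-bromo-3-methylbut-2-ene) | CC(C)=CCBr | starting material
4 | 7-(methoxymethoxy)-5-(3-methylbut-2-enyloxy)-4H-chromen-4-one | COCOc1cc(OCC=C(C)C)c2c(=O)ccoc2c1 | intermediate
5 | 7-(methoxymethoxy)-6-(2-methylbut-3-en-2-yl)-6H-chromene-4,5-dione (ortho-dienone, racemic at C6) | C=CC(C)(C)C1C(OCOC)=CC2=C(C1=O)C(=O)C=CO2 | intermediate (not isolated)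
6 | 7-(methoxymethoxy)-8-(3-methylbut-2-enyl)-8H-chromene-4,5-dione (para-dienone, racemic at C8) | CC(C)=CCC1C(OCOC)=CC(=O)C2=C1OC=CC2=O | intermediate (not isolated)
7 | 5-hydroxy-7-(methoxymethoxy)-8-(3-methylbut-2-enyl)-4H-chromen-4-one | COCOc1cc(O)c2c(=O)ccoc2c1CC=C(C)C | intermediate
8 | sodium 7-(methoxymethoxy)-8-(3-methylbut-2-enyl)-4-oxo-4H-chromen-5-olate | [Na+].COCOc1cc([O-])c2c(=O)ccoc2c1CC=C(C)C | intermediate (not isolated)
9 | 5,7-bis(methoxymethoxy)-8-(3-methylbut-2-enyl)-4H-chromen-4-one | COCOc1cc(OCOC)c2c(=O)ccoc2c1CC=C(C)C | intermediate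
10 | 5-bromosalicylaldehyde (5-bromo-2-hydroxybenzaldehyde) | O=Cc1cc(Br)ccc1O | starting material
11 | 5-bromo-2-(methoxymethoxy)benzaldehyde | COCOc1ccc(Br)cc1C=O | intermediate
12 | 5-bromo-2-(methoxymethoxy)phenyl formate | COCOc1ccc(Br)cc1OC=O | intermediate (not isolated)
13 | 5-bromo-2-(methoxymethoxy)phenol | COCOc1ccc(Br)cc1O | intermediate
14 | [5-bromo-2-(methoxymethoxy)phenoxy](tert-butyl)dimethylsilane | COCOc1ccc(Br)cc1O[Si](C)(C)C(C)(C)C | intermediate
15 | [3-(tert-butyldimethylsilyloxy)-4-(methoxymethoxy)phenyl]lithium | COCOc1ccc([Li])cc1O[Si](C)(C)C(C)(C)C | intermediate (not isolated)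
16 | lithium [3-(tert-butyldimethylsilyloxy)-4-(methoxymethoxy)phenyl]triisopropoxyborate | [Li+].COCOc1ccc([B-](OC(C)C)(OC(C)C)OC(C)C)cc1O[Si](C)(C)C(C)(C)C | intermediate (not isolated)
17 | [3-(tert-butyldimethylsilyloxy)-4-(methoxymethoxy)phenyl]boronic acid | COCOc1ccc(B(O)O)cc1O[Si](C)(C)C(C)(C)C | intermediate
18 | (2S)-2-[3-(tert-butyldimethylsilyloxy)-4-(methoxymethoxy)phenyl]-5,7-bis(methoxymethoxy)-8-(3-methylbut-2-enyl)chroman-4-one | COCOc1ccc([C@@H]2CC(=O)c3c(OCOC)cc(OCOC)c(CC=C(C)C)c3O2)cc1O[Si](C)(C)C(C)(C)C | intermediate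
19 | (2S)-2-[3-hydroxy-4-(methoxymethoxy)phenyl]-5,7-bis(methoxymethoxy)-8-(3-methylbut-2-enyl)chroman-4-one | COCOc1ccc([C@@H]2CC(=O)c3c(OCOC)cc(OCOC)c(CC=C(C)C)c3O2)cc1O | intermediate
20 | 2-methylbut-3-en-2-ol | C=CC(C)(C)O | starting material
21 | lithium 2-methylbut-3-en-2-olate | [Li+].[O-]C(C)(C)C=C | intermediate (not isolated)
22 | methyl 2-methylbut-3-en-2-yl carbonate | C=CC(C)(C)OC(=O)OC | intermediate
23 | (2S)-2-[3-(2-methylbut-3-en-2-yloxy)-4-(methoxymethoxy)phenyl]-5,7-bis(methoxymethoxy)-8-(3-methylbut-2-enyl)chroman-4-one | C=CC(C)(C)Oc1cc([C@@H]2CC(=O)c3c(OCOC)cc(OCOC)c(CC=C(C)C)c3O2)ccc1OCOC | intermediate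
24 | (2S)-2-[4-(methoxymethoxy)-6-(3-methylbut-2-enyl)-5-oxocyclohexa-1,3-dien-1-yl]-5,7-bis(methoxymethoxy)-8-(3-methylbut-2-enyl)chroman-4-one (ring-B dienone, both configurations at the sp3 carbon C2') | CC(C)=CCC1C(=O)C(OCOC)=CC=C1[C@@H]2CC(=O)c3c(OCOC)cc(OCOC)c(CC=C(C)C)c3O2 | intermediate (not isolated)
25 | (2S)-2-[3-hydroxy-4-(methoxymethoxy)-2-(3-methylbut-2-enyl)phenyl]-5,7-bis(methoxymethoxy)-8-(3-methylbut-2-enyl)chroman-4-one | COCOc1ccc([C@@H]2CC(=O)c3c(OCOC)cc(OCOC)c(CC=C(C)C)c3O2)c(CC=C(C)C)c1O | intermediate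
26 | (2S)-2-[3-methoxy-4-(methoxymethoxy)-2-(3-methylbut-2-enyl)phenyl]-5,7-bis(methoxymethoxy)-8-(3-methylbut-2-enyl)chroman-4-one | COCOc1ccc([C@@H]2CC(=O)c3c(OCOC)cc(OCOC)c(CC=C(C)C)c3O2)c(CC=C(C)C)c1OC | intermediate
27 | (2S)-5,7-dihydroxy-2-[4-hydroxy-3-methoxy-2-(3-methylbut-2-enyl)phenyl]-8-(3-methylbut-2-enyl)chroman-4-one | COc1c(O)ccc([C@@H]2CC(=O)c3c(O)cc(O)c(CC=C(C)C)c3O2)c1CC=C(C)C | target

**Step count**

Total: 15 steps. Longest linear sequence: 10 steps (steps 1–4 or steps 5–8, then 9, 10, 12, 13, 14, 15); step 11 is a one-step side branch.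

**Steps most likely to fail**

1. Step 13. Three processes could take over: heterolysis of the tertiary allylic C–O bond with loss of isoprene back to phenol 19; a slow shift into the crowded C2', so that the shift to C4' and onward Cope migration to C6' competes; and acid-trace cyclisation of the new ortho-prenylphenol onto its own alkene. The fallback moves the same [3,3] shift to the small bromoarene, where forcing conditions are harmless, and installs the methyl ether before the rings are joined. It sets out from phenol 13 and comes back to the route at 26.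
   - O-Alkylation of 13 with carbonate 22 and Pd(PPh3)4 in THF should give 4-bromo-2-(2-methylbut-3-en-2-yloxy)-1-(methoxymethoxy)benzene F1.
   - Heating F1 in toluene or N,N-diethylaniline at 110–130 °C should take it through 5-bromo-2-(methoxymethoxy)-6-(3-methylbut-2-enyl)cyclohexa-2,4-dien-1-one F2 to 3-bromo-6-(methoxymethoxy)-2-(3-methylbut-2-enyl)phenol F3, because the only ortho CH is the one next to C–Br.
   - MeI and K2CO3 in acetone should give 1-bromo-3-methoxy-4-(methoxymethoxy)-2-(3-methylbut-2-enyl)benzene F4.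
   - Bromine–lithium exchange with n-BuLi in the presence of B(Oi-Pr)3 at −78 °C, through [3-methoxy-4-(methoxymethoxy)-2-(3-methylbut-2-enyl)phenyl]lithium F5 and lithium triisopropoxy[3-methoxy-4-(methoxymethoxy)-2-(3-methylbut-2-enyl)phenyl]borate F6, then mild hydrolysis, should give [3-methoxy-4-(methoxymethoxy)-2-(3-methylbut-2-enyl)phenyl]boronic acid F7.
   - Rhodium-catalysed asymmetric 1,4-addition of F7 to chromone 9 under the conditions of step 9, with higher loading and longer time for the ortho-substituted boronic acid, should give 26 directly; step 15 follows.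

2. Step 9. The electron-rich, 5- and 8-substituted chromone may turn over slowly, the boronic acid may protodeboronate, and the ee may erode if the rhodium enolate or the product opens to the chalcone and recloses without control. The fallback replaces asymmetric catalysis by resolution. It sets out from chromone 9 and boronic acid 17 and comes back at 18.
   - Conjugate addition with Pd(OCOCF3)2 (divalent palladium) and 2,2'-bipyridine in AcOH/THF/H2O at 60 °C should give rac-2-[3-(tert-butyldimethylsilyloxy)-4-(methoxymethoxy)phenyl]-5,7-bis(methoxymethoxy)-8-(3-methylbut-2-enyl)chroman-4-one F8.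
   - Preparative HPLC on a chiral stationary phase separates (2S)-18 from (2R)-2-[3-(tert-butyldimethylsilyloxy)-4-(methoxymethoxy)phenyl]-5,7-bis(methoxymethoxy)-8-(3-methylbut-2-enyl)chroman-4-one F9, which is set aside.

3. Step 15. Brønsted acid may cyclise the 8-prenyl group onto the freed 7-OH (2,2-dimethylchroman formation), hydrate the prenyl alkenes, or epimerise C2 before all three MOM groups are gone. The fallback avoids protic acid by exchanging the acetals for silyl ethers. It sets out from 26 and comes back at 27.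
   - Me3SiOSO2CF3 and 2,2'-bipyridyl in CH2Cl2/MeCN at 0 °C should convert the three aryl MOM ethers, through pyridinium-type intermediates, into (2S)-2-[3-methoxy-2-(3-methylbut-2-enyl)-4-(trimethylsilyloxy)phenyl]-8-(3-methylbut-2-enyl)-5,7-bis(trimethylsilyloxy)chroman-4-one F10.
   - Adding water at rt should hydrolyse F10 to 27 under nearly neutral conditions.

**Further compounds**

F1 | step 13 | 4-bromo-2-(2-methylbut-3-en-2-yloxy)-1-(methoxymethoxy)benzene | C=CC(C)(C)Oc1cc(Br)ccc1OCOC
F2 | step 13 | 5-bromo-2-(methoxymethoxy)-6-(3-methylbut-2-enyl)cyclohexa-2,4-dien-1-one | CC(C)=CCC1C(=O)C(OCOC)=CC=C1Br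
F3 | step 13 | 3-bromo-6-(methoxymethoxy)-2-(3-methylbut-2-enyl)phenol | COCOc1ccc(Br)c(CC=C(C)C)c1O
F4 | step 13 | 1-bromo-3-methoxy-4-(methoxymethoxy)-2-(3-methylbut-2-enyl)benzene | COCOc1ccc(Br)c(CC=C(C)C)c1OC
F5 | step 13 | [3-methoxy-4-(methoxymethoxy)-2-(3-methylbut-2-enyl)phenyl]lithium | COCOc1ccc([Li])c(CC=C(C)C)c1OC
F6 | step 13 | lithium triisopropoxy[3-methoxy-4-(methoxymethoxy)-2-(3-methylbut-2-enyl)phenyl]borate | [Li+].COCOc1ccc([B-](OC(C)C)(OC(C)C)OC(C)C)c(CC=C(C)C)c1OC
F7 | step 13 | [3-methoxy-4-(methoxymethoxy)-2-(3-methylbut-2-enyl)phenyl]boronic acid | COCOc1ccc(B(O)O)c(CC=C(C)C)c1OC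
F8 | step 9 | rac-2-[3-(tert-butyldimethylsilyloxy)-4-(methoxymethoxy)phenyl]-5,7-bis(methoxymethoxy)-8-(3-methylbut-2-enyl)chroman-4-one | COCOc1ccc(C2CC(=O)c3c(OCOC)cc(OCOC)c(CC=C(C)C)c3O2)cc1O[Si](C)(C)C(C)(C)C
F9 | step 9 | (2R)-2-[3-(tert-butyldimethylsilyloxy)-4-(methoxymethoxy)phenyl]-5,7-bis(methoxymethoxy)-8-(3-methylbut-2-enyl)chroman-4-one | COCOc1ccc([C@H]2CC(=O)c3c(OCOC)cc(OCOC)c(CC=C(C)C)c3O2)cc1O[Si](C)(C)C(C)(C)C
F10 | step 15 | (2S)-2-[3-methoxy-2-(3-methylbut-2-enyl)-4-(trimethylsilyloxy)phenyl]-8-(3-methylbut-2-enyl)-5,7-bis(trimethylsilyloxy)chroman-4-one | COc1c(O[Si](C)(C)C)ccc([C@@H]2CC(=O)c3c(O[Si](C)(C)C)cc(O[Si](C)(C)C)c(CC=C(C)C)c3O2)c1CC=C(C)C
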